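How much of the electrophile has reacted after 2.5 min at each of three nucleophile charges?

in all of them: electrophile 0.18 M

| charge | nucleophile | protic impurity | remark | time |
|---|---|---|---|---|
| grey | 0.28 M | 0.036 M | run made earlier |  |
| red | 0.40 M | 0.036 M | run made earlier |  |
| teal | 0.99 M | 0.036 M | run made earlier |  |
| north-east | 0.860 M | 0.0360 M |  | 2.5 min |
| south | 0.430 M | 0.0360 M |  | 2.5 min |
| south-west | 0.220 M | 0.0360 M |  | 2.5 min |

| run | time / min | electrophile / % | product / % |
|---|---|---|---|
| grey | 0.500 | 82.9 | 16.5 |
| grey | 1.00 | 71.7 | 27.4 |
| grey | 1.50 | 65.1 | 36.1 |
| grey | 2.00 | 59.1 | 41.5 |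
| grey | 2.50 | 54.2 | 46.1 |
| red | 0.200 | 87.3 | 11.9 |
| red | 0.667 | 70.5 | 29.6 |
| red | 1.33 | 54.2 | 45.5 |
| red | 2.00 | 43.2 | 55.6 |
| red | 2.50 | 39.1 | 61.7 |
| teal | 0.500 | 47.2 | 52.1 |
| teal | 1.00 | 25.8 | 74.0 |
| teal | 1.50 | 14.2 | 84.8 |
| teal | 2.00 | 8.0 | 92.0 |
| teal | 2.50 | 5.5 | 94.6 |

(readings scatter by 0.5 percentage points)
- part of the electrophile that has reacted at the end, north-east
- part of the electrophile that has reacted at the end, south
- part of the electrophile that has reacted at the end, south-west
- what raising the concentration of nucleophile from its lowest to its highest value here does to the part of the electrophile that has reacted (changes below 5 percentage points count as none) (it rises / it falls / no change)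
- a species is counted by the electrophile in it: one homo dimer counts as two
- amounts and yields of acid set free count idle adduct too
- the numbers in the tables scatter by 0.5 percentage points (one standard deviation)
- what may be going on: nucleophile + acid set free <-> idle adduct; 2 electrophile -> homo dimer; electrophile + nucleophile -> acid set free + product; nucleophile + protic impurity -> quenched reagent; nucleophile + acid set free <-> protonated nucleophile

A bench rule says that nucleophile in excess stays nearly constant, so the electrophile decays by pseudo-first-order kinetics and goes to the end. By equivalents, south-west qualifies, with 1.22 nucleophile per electrophile. The rule can be tested on the grey run, where its specific loss rate s, the fall in ln(electrophile) per minute, should hold steady.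

first window: s = 0.375 /min
last window: s = 0.173 /min

So s sinks by a factor F = 2.17. If s follows free nucleophile, which starts at the charge less the protic impurity, U = 0.244 M, the electrophile lost at mid-window gives the nucleophile used per electrophile:

first window: x = 0.0154 M
last window: x = 0.0780 M
n = (F − 1)U/(F·x(last) − x(first)) = 1.85

This reading is taken as two, and there the bench rule meets its border. With charges N, h and E of nucleophile, protic impurity and electrophile, the ratio C = (N − h)/(2E) is 0.511 for south-west: the cover, the share of the charged electrophile that the usable nucleophile can pay for at two apiece. South has 1.09 and north-east 2.29. South-west lies below one, so this reckoning expects its reacted part to level off near that share, given time.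

The forecast gives 92 % (89.5 % to 94.5 %) for north-east, 65 % (62 % to 68 %) for south and 36 % (32.5 % to 39.5 %) for south-west, and says of the trend: it rises. Its ground: “Each product frees acid that ties up a second nucleophile”.

The flasks give 92.1 % in north-east, 64.9 % in south and 36.0 % in south-west; from the lowest to the highest nucleophile charge the answer to the trend is: it rises, by 56 percentage points.

    nucleophile + acid set free ⇌ idle adduct, settled at all times (K = 4.20 /M)
    2 electrophile → homo dimer (k = 2.30 × 10⁻⁵ /M/s)
    electrophile + nucleophile → acid set free + product (k = 0.0290 /M/s)
    nucleophile + protic impurity → quenched reagent (k = 1.90 /M/s)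
    nucleophile + acid set free ⇌ protonated nucleophile, settled at all times (K = 32000 /M)

In south, the path to quenched reagent had half of its turnover up to 2.5 min behind it by 0.873 s, earlier than the 0.685 min of the path to product, and at 2.50 min the flask held 0 % of its protic impurity and 0.117 M of protonated nucleophile. South-west, with cover 0.511, ran on to 52.4 % reacted at 25.0 min, close to its cover, with 0.324 % of its nucleophile free. A further flask, like south but with 0.11 M of nucleophile, has cover 0.206 and stands at 15.8 % reacted at 2.50 min, with 15.9 % of its nucleophile free.

The data are simulated from invented constants; scatter was added.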